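**Retrosynthetic overview**

1. The free acid groups on C3 of the isochromanone and on the succinate CH2 come from oxidative cleavage of one cyclohexene C=C; the phenols and the third acid are released by a final hydrogenolysis.
2. The δ-lactone is cut at the C1–C8a bond and at the O2–C3 bond: CO2 is inserted between an aryl C–Br and the neighbouring alkene carbon of a 2-arylcyclohex-3-ene-1-carboxylate by a one-pot carboxylation/iodolactonization.
3. Enabling feature: C3 is bonded to C4, C4 to C4a, and C4a is ortho to C8a; with C3, C4, the succinate CH and CH2 and the two future carboxyl carbons drawn as one cyclohexene ring, a carboxylate on C8a reaches C3 in a 6-exo closure whose cis ring fusion is the 3,4-cis relationship of the target.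
4. The cyclohexene is a Diels–Alder adduct of an (E)-1-arylbutadiene and a chiral acrylimide (sets C4); epimerization to the trans ester sets the succinate centre.
5. Ring order: cyclohexene (Diels–Alder), then δ-lactone (key step), then cleavage of the cyclohexene.

Key step: step 8

Remark: the SMILES defines the 3,4-cis lactone (3S,4R) with an (R) succinate carbon; the route is built for exactly this isomer.
Remark: the facial sense of the cycloaddition is taken from the chelate model of N-acryloyl oxazolidinones (diene adds anti to the 4-benzyl group), which calls for the (R)-auxiliary.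

**Step 1**
Reactants: 1 5-bromo-1,2,3-trimethoxybenzene
Product: 2 6-bromo-2,3,4-trimethoxybenzaldehyde
Conditions: Cl2CHOMe, TiCl4, CH2Cl2, −10 °C → rt; H2O
Reagents that add atoms: dichloromethyl methyl ether (ClC(Cl)OC); water (O)
Why: Rieche formylation; the two free ring positions are equivalent and each is ortho and para to a methoxy group, so only one aldehyde can form.

**Step 2**
Reactants: 2 6-bromo-2,3,4-trimethoxybenzaldehyde
Product: 3 6-bromo-2,3,4-trihydroxybenzaldehyde
Conditions: BBr3 (4 equiv), CH2Cl2, −78 °C → rt; H2O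
Reagents that add atoms: none
Why: Lewis-acid cleavage of aryl methyl ethers with BBr3, which leaves the aldehyde and the aryl bromide intact and allows a benzyl-only protecting-group set for a neutral last step.

**Step 3**
Reactants: 3 6-bromo-2,3,4-trihydroxybenzaldehyde
Product: 4 2,3,4-tris(benzyloxy)-6-bromobenzaldehyde
Conditions: BnBr (3.6 equiv), K2CO3, DMF, 60 °C, argon
Reagents that add atoms: benzyl bromide (BrCc1ccccc1)
Why: Williamson ether synthesis on the three phenoxides, run under argon because the triol is air-sensitive in base.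

**Step 4**
Reactants: 4 2,3,4-tris(benzyloxy)-6-bromobenzaldehyde; 5 diethyl allylphosphonate
Product: 6 1,2,3-tris(benzyloxy)-5-bromo-4-[(1E)-buta-1,3-dien-1-yl]benzene
Conditions: 5, n-BuLi, THF, −78 °C; HMPA; then 4, −78 °C → rt
Reagents that add atoms: none
Why: Horner–Wadsworth–Emmons olefination with the α-lithiated allylphosphonate, which should give the (E)-diene; the base is consumed before the aryl bromide is added.

**Step 5**
Reactants: 7 (R)-4-benzyloxazolidin-2-one; 8 acryloyl chloride
Product: 9 (R)-3-acryloyl-4-benzyloxazolidin-2-one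
Conditions: MeMgBr (1.0 equiv), THF, 0 °C; then 8, −78 → 0 °C
Reagents that add atoms: none
Why: N-acylation of the bromomagnesium oxazolidinide, which limits polymerization of the acryloyl group.

**Step 6**
Reactants: 6 1,2,3-tris(benzyloxy)-5-bromo-4-[(1E)-buta-1,3-dien-1-yl]benzene; 9 (R)-3-acryloyl-4-benzyloxazolidin-2-one
Product: 10 (4R)-4-benzyl-3-{(1S,2R)-2-[2,3,4-tris(benzyloxy)-6-bromophenyl]cyclohex-3-ene-1-carbonyl}oxazolidin-2-one
Conditions: Et2AlCl (1.4 equiv), CH2Cl2, −78 → −20 °C; 1 M HCl
Reagents that add atoms: none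
Why: Auxiliary-controlled Diels–Alder reaction: Et2AlCl chelates both carbonyls of the s-cis acrylimide and the diene adds anti to the 4-benzyl group with ortho regiochemistry and endo geometry, which should set the aryl-bearing centre (later C4) as 2R and the carbonyl-bearing centre as 1S (cis).

**Step 7**
Reactants: 10 (4R)-4-benzyl-3-{(1S,2R)-2-[2,3,4-tris(benzyloxy)-6-bromophenyl]cyclohex-3-ene-1-carbonyl}oxazolidin-2-one
Product: 12 benzyl (1R,2R)-2-[2,3,4-tris(benzyloxy)-6-bromophenyl]cyclohex-3-ene-1-carboxylate, via cis benzyl ester 11 (not isolated)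
Conditions: BnOH (2.5 equiv), n-BuLi (1.5 equiv), THF, 0 °C; then t-BuOK (0.3 equiv), 0 °C → rt; 1 M HCl
Reagents that add atoms: benzyl alcohol (OCc1ccccc1)
Why: Exocyclic transesterification of the imide with lithium benzyloxide followed by alkoxide-mediated epimerization of the ester α-centre to the thermodynamically favoured trans (diequatorial) isomer, which sets the later succinate centre relative to the fixed aryl-bearing centre.

**Step 8**
Reactants: 12 benzyl (1R,2R)-2-[2,3,4-tris(benzyloxy)-6-bromophenyl]cyclohex-3-ene-1-carboxylate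
Product: 14 benzyl (1R,4S,4aS,10bR)-8,9,10-tris(benzyloxy)-4-iodo-6-oxo-1,2,3,4,4a,10b-hexahydro-6H-benzo[c]chromene-1-carboxylate, via zinc benzoate 13 (not isolated)
Conditions: Pd(OAc)2 (5 mol%), tBuXPhos (10 mol%), Et2Zn (2 equiv), CO2 (10 atm), DMA/hexane, 40 °C; vent; then THF, sat. aq. NaHCO3, I2 (3 equiv), KI, 0 °C → rt, dark
Reagents that add atoms: carbon dioxide (O=C=O); iodine (II)
Why: Oxidative addition of the aryl bromide to zerovalent palladium, insertion of CO2 into the aryl–palladium bond and transmetalation to zinc give the zinc benzoate 13 (aryl–carboxyl bond); iodine then forms an iodonium ion on the cyclohexene, which the ortho carboxylate opens at the alkene carbon next to the aryl-bearing carbon (carboxyl oxygen–carbon bond). The closest known reaction types are the palladium-catalysed carboxylation of aryl bromides with CO2 and Et2Zn and the iodolactonization of cyclohex-2-enyl-substituted carboxylic acids. The δ-lactone closes in the 6-exo-trig mode; the 7-endo closure at the remote alkene carbon is disfavoured. The new C–O centre (C4a, later C3 of the isochromanone) is set cis to the aryl group because the tethered carboxylate can only attack axially on the face of its own anchor at C10b (cis ring fusion), and the C–I centre (C4) follows from anti addition. The step needs carboxylation beside a benzyl ester and an alkene, which catalytic CO2 insertion secures where an aryllithium would attack the ester, and it needs the benzoate rather than the ester or the ortho benzyloxy oxygen to open the iodonium ion, which the anionic carboxylate secures.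

**Step 9**
Reactants: 14 benzyl (1R,4S,4aS,10bR)-8,9,10-tris(benzyloxy)-4-iodo-6-oxo-1,2,3,4,4a,10b-hexahydro-6H-benzo[c]chromene-1-carboxylate
Product: 15 benzyl (1R,4aR,10bR)-8,9,10-tris(benzyloxy)-6-oxo-1,2,4a,10b-tetrahydro-6H-benzo[c]chromene-1-carboxylate
Conditions: DBU (3 equiv), toluene, 80 °C
Reagents that add atoms: none
Why: E2 dehydroiodination: the axial iodide has an anti-periplanar hydrogen only on the CH2 side, so the alkene should form between C3 and C4, exactly the bond to be cleaved.

**Step 10**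
Reactants: 15 benzyl (1R,4aR,10bR)-8,9,10-tris(benzyloxy)-6-oxo-1,2,4a,10b-tetrahydro-6H-benzo[c]chromene-1-carboxylate
Product: 17 (3S,4R)-5,6,7-tris(benzyloxy)-4-[(2R)-1-(benzyloxy)-3-carboxy-1-oxopropan-2-yl]-1-oxo-3,4-dihydro-1H-isochromene-3-carboxylic acid, via dialdehyde 16 (not isolated)
Conditions: O3, CH2Cl2, −78 °C, to the first blue tint; PPh3, −78 °C → rt; then NaClO2, NaH2PO4, 2-methyl-2-butene, t-BuOH/H2O, 0 °C → rt
Reagents that add atoms: ozone ([O-][O+]=O); sodium chlorite ([Na+].[O-]Cl=O)
Why: Ozonolysis of the only alkene followed by Pinnick oxidation turns the two alkene carbons into the C3 carboxylic acid and the CH2CO2H group under non-basic conditions that should not epimerize the α-acyloxy centre.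

**Step 11**
Reactants: 17 (3S,4R)-5,6,7-tris(benzyloxy)-4-[(2R)-1-(benzyloxy)-3-carboxy-1-oxopropan-2-yl]-1-oxo-3,4-dihydro-1H-isochromene-3-carboxylic acid
Product: 18 (2R)-2-[(3S,4R)-3-carboxy-5,6,7-trihydroxy-1-oxo-3,4-dihydro-1H-isochromen-4-yl]butanedioic acid
Conditions: H2 (1 atm), 10% Pd/C, THF/MeOH, rt
Reagents that add atoms: none
Why: Hydrogenolysis of the three aryl benzyl ethers and the benzyl ester under neutral conditions, which should leave the lactone closed and all three stereocentres untouched.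

**Compound list**

1 | 5-bromo-1,2,3-trimethoxybenzene | COc1cc(Br)cc(OC)c1OC | starting material
2 | 6-bromo-2,3,4-trimethoxybenzaldehyde | COc1cc(Br)c(C=O)c(OC)c1OC | intermediate
3 | 6-bromo-2,3,4-trihydroxybenzaldehyde | Oc1cc(Br)c(C=O)c(O)c1O | intermediate
4 | 2,3,4-tris(benzyloxy)-6-bromobenzaldehyde | O=Cc1c(Br)cc(OCc2ccccc2)c(OCc2ccccc2)c1OCc1ccccc1 | intermediate
5 | diethyl allylphosphonate | C=CCP(=O)(OCC)OCC | starting material
6 | 1,2,3-tris(benzyloxy)-5-bromo-4-[(1E)-buta-1,3-dien-1-yl]benzene | C=C/C=C/c1c(Br)cc(OCc2ccccc2)c(OCc2ccccc2)c1OCc1ccccc1 | intermediate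
7 | (R)-4-benzyloxazolidin-2-one | O=C1N[C@H](Cc2ccccc2)CO1 | starting material
8 | acryloyl chloride | C=CC(=O)Cl | starting material
9 | (R)-3-acryloyl-4-benzyloxazolidin-2-one | C=CC(=O)N1[C@H](Cc2ccccc2)COC1=O | intermediate
10 | (4R)-4-benzyl-3-{(1S,2R)-2-[2,3,4-tris(benzyloxy)-6-bromophenyl]cyclohex-3-ene-1-carbonyl}oxazolidin-2-one | O=C(N1[C@H](Cc2ccccc2)COC1=O)[C@H]1CCC=C[C@H]1c1c(Br)cc(OCc2ccccc2)c(OCc2ccccc2)c1OCc1ccccc1 | intermediate
11 | benzyl (1S,2R)-2-[2,3,4-tris(benzyloxy)-6-bromophenyl]cyclohex-3-ene-1-carboxylate (cis ester, not isolated) | O=C(OCc1ccccc1)[C@H]1CCC=C[C@H]1c1c(Br)cc(OCc2ccccc2)c(OCc2ccccc2)c1OCc1ccccc1 | intermediate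
12 | benzyl (1R,2R)-2-[2,3,4-tris(benzyloxy)-6-bromophenyl]cyclohex-3-ene-1-carboxylate | O=C(OCc1ccccc1)[C@@H]1CCC=C[C@H]1c1c(Br)cc(OCc2ccccc2)c(OCc2ccccc2)c1OCc1ccccc1 | intermediate
13 | 3,4,5-tris(benzyloxy)-2-[(1R,6R)-6-(benzyloxycarbonyl)cyclohex-2-en-1-yl]benzoic acid, present as its zinc carboxylate (not isolated) | O=C(OCc1ccccc1)[C@@H]1CCC=C[C@H]1c1c(C(=O)O)cc(OCc2ccccc2)c(OCc2ccccc2)c1OCc1ccccc1 | intermediate
14 | benzyl (1R,4S,4aS,10bR)-8,9,10-tris(benzyloxy)-4-iodo-6-oxo-1,2,3,4,4a,10b-hexahydro-6H-benzo[c]chromene-1-carboxylate | O=C(OCc1ccccc1)[C@@H]1CC[C@H](I)[C@H]2OC(=O)c3cc(OCc4ccccc4)c(OCc4ccccc4)c(OCc4ccccc4)c3[C@@H]12 | intermediate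
15 | benzyl (1R,4aR,10bR)-8,9,10-tris(benzyloxy)-6-oxo-1,2,4a,10b-tetrahydro-6H-benzo[c]chromene-1-carboxylate | O=C(OCc1ccccc1)[C@@H]1CC=C[C@H]2OC(=O)c3cc(OCc4ccccc4)c(OCc4ccccc4)c(OCc4ccccc4)c3[C@@H]12 | intermediate
16 | benzyl (2R)-2-[(3S,4R)-5,6,7-tris(benzyloxy)-3-formyl-1-oxo-3,4-dihydro-1H-isochromen-4-yl]-4-oxobutanoate (not isolated) | O=CC[C@@H](C(=O)OCc1ccccc1)[C@@H]1c2c(cc(OCc3ccccc3)c(OCc3ccccc3)c2OCc2ccccc2)C(=O)O[C@@H]1C=O | intermediate
17 | (3S,4R)-5,6,7-tris(benzyloxy)-4-[(2R)-1-(benzyloxy)-3-carboxy-1-oxopropan-2-yl]-1-oxo-3,4-dihydro-1H-isochromene-3-carboxylic acid | O=C(O)C[C@@H](C(=O)OCc1ccccc1)[C@@H]1c2c(cc(OCc3ccccc3)c(OCc3ccccc3)c2OCc2ccccc2)C(=O)O[C@@H]1C(=O)O | intermediate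
18 | (2R)-2-[(3S,4R)-3-carboxy-5,6,7-trihydroxy-1-oxo-3,4-dihydro-1H-isochromen-4-yl]butanedioic acid | O=C(O)C[C@@H](C(=O)O)[C@@H]1c2c(cc(O)c(O)c2O)C(=O)O[C@@H]1C(=O)O | target

**Count and risks**

Total: 11 steps. Longest linear sequence: 10 steps (steps 1–4 and 6–11); step 5 is a one-step side branch.

Step 8 (key step). CO2 insertion at the hindered, electron-rich arylpalladium may be slow, so that protodebromination, ethyl transfer from zinc or double-bond migration by a palladium hydride takes over. Fallback, from 12: Miyaura borylation (B2pin2, Pd(dppf)Cl2, KOAc, dioxane, 90 °C) should give the boronate benzyl (1R,2R)-2-[2,3,4-tris(benzyloxy)-6-(4,4,5,5-tetramethyl-1,3,2-dioxaborolan-2-yl)phenyl]cyclohex-3-ene-1-carboxylate F1. Copper-catalysed carboxylation of the C–B bond (CuI, a bis(oxazoline) ligand, CsF, CO2 1 atm, DMF, 90 °C; 1 M HCl) should then give the acid 13, now isolated. Separate iodolactonization (I2, NaHCO3, THF/H2O, 0 °C) returns to the route at 14.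

Step 6. The hindered, electron-rich diene may polymerize under the aluminium Lewis acid, or endo and facial selectivity may be poor. Fallback, from 6: catalyst-controlled cycloaddition with the achiral dienophile 3-acryloyloxazolidin-2-one and the milder Lewis acid [Cu((S,S)-t-Bu-box)](SbF6)2 (10 mol%, CH2Cl2, −20 °C → rt), a system with precedent for 1-arylbutadienes, should give 3-{(1S,2R)-2-[2,3,4-tris(benzyloxy)-6-bromophenyl]cyclohex-3-ene-1-carbonyl}oxazolidin-2-one F2. Treatment of F2 under the conditions of step 7 returns to the route at 12.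

Step 10. Ozone may over-oxidize the electron-rich tris(benzyloxy)arene or the benzyl ethers, and the α-acyloxy aldehyde may epimerize during work-up. Fallback, from 15: dihydroxylation (OsO4 cat., NMO, acetone/H2O, rt), expected anti to the allylic lactone oxygen, should give the diol benzyl (1R,3S,4S,4aS,10bR)-8,9,10-tris(benzyloxy)-3,4-dihydroxy-6-oxo-1,2,3,4,4a,10b-hexahydro-6H-benzo[c]chromene-1-carboxylate F3. Glycol cleavage (NaIO4, THF/H2O, 0 °C) returns to the route at 16, which is oxidized to 17 with NaClO2 as in step 10.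

**Further compounds**

F1 | step 8 | benzyl (1R,2R)-2-[2,3,4-tris(benzyloxy)-6-(4,4,5,5-tetramethyl-1,3,2-dioxaborolan-2-yl)phenyl]cyclohex-3-ene-1-carboxylate | O=C(OCc1ccccc1)[C@@H]1CCC=C[C@H]1c1c(B2OC(C)(C)C(C)(C)O2)cc(OCc2ccccc2)c(OCc2ccccc2)c1OCc1ccccc1
F2 | step 6 | 3-{(1S,2R)-2-[2,3,4-tris(benzyloxy)-6-bromophenyl]cyclohex-3-ene-1-carbonyl}oxazolidin-2-one | O=C(N1CCOC1=O)[C@H]1CCC=C[C@H]1c1c(Br)cc(OCc2ccccc2)c(OCc2ccccc2)c1OCc1ccccc1
F3 | step 10 | benzyl (1R,3S,4S,4aS,10bR)-8,9,10-tris(benzyloxy)-3,4-dihydroxy-6-oxo-1,2,3,4,4a,10b-hexahydro-6H-benzo[c]chromene-1-carboxylate | O=C(OCc1ccccc1)[C@@H]1C[C@H](O)[C@H](O)[C@H]2OC(=O)c3cc(OCc4ccccc4)c(OCc4ccccc4)c(OCc4ccccc4)c3[C@@H]12
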